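The pitfall I watched for was reading this share as a yield: it is a ratio among products, and a small sum of products can still give a high ratio.

common to all: substrate 2.0 mM; gas 0.24 mM (held); time 6.0 min
- Friday's: temperature −35 °C
- Wednesday's: temperature 25 °C
- Thursday's: temperature 55 °C
- Monday's: temperature −5 °C

* which flask leads in share of target in all that became target or isomer of the product or side product ("all alike" within 1.5 percentage points) (Friday's / Wednesday's / Thursday's / Monday's / all alike)
* share of target in all that became target or isomer of the product or side product, Friday's
* share of target in all that became target or isomer of the product or side product, Wednesday's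
* share of target in all that became target or isomer of the product or side product, Thursday's
* share of target in all that became target or isomer of the product or side product, Monday's

- percent here means substrate units held: one side product counts as two
- at the start none of partner is dissolved
- all constants are for 25 °C and move with temperature by the activation energies and enthalpies

    substrate + partner → intermediate (k1 = 250 L mol⁻¹ s⁻¹, Ea1 = 35.0 kJ mol⁻¹)
    intermediate → target (k2 = 0.022 s⁻¹, Ea2 = 86.0 kJ mol⁻¹)
    target ⇌ isomer of the product (K3 = 8.0, k3 = 0.026 s⁻¹, Ea3 = 88.0 kJ mol⁻¹, ΔH3 = 6.00 kJ mol⁻¹)
    gas ⇌ partner, rate k4*(csat - [partner]) (k4 = 1.0 s⁻¹, csat = 0.24 mM)
    substrate + target → side product (k5 = 9.6 L mol⁻¹ s⁻¹, Ea5 = 52.0 kJ mol⁻¹)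
    (constants at 25 °C)

1. **Main steps.** Substrate couples with dissolved partner to give intermediate, and intermediate converts to target. In Friday's, with c partner taken at 0.24 mM, the coupling is pseudo-first-order in substrate at 6.16 h⁻¹. Partner crosses over at 1.0 s⁻¹, against a demand of 0.0143 s⁻¹ at full charge, so I kept c partner at saturation. With these steps target is the one product, and the share is 100%.

2. **Isomerisation added.** In Friday's, target goes to isomer of the product at 0.0122 h⁻¹. While c intermediate grows with time, c target grows with its square. Integrating the rate of isomer formation and dividing by c target cancels the feed, so c isomer over c target is the pace times t/3. This costs 0.0407%.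

3. **Side reaction added.** Each event removes a target and counts two units, so its pace is twice k5 times c substrate. Target is made late, and weighting by the square of time puts the mean at 3/4 of the time, where c substrate is 1.26 mM. In Friday's that gives 0.441 h⁻¹, faster than isomerisation.

4. **Drain number.** The sum of the two paces times t/3 is 1.51%, the drain number: units lost from target per unit of target formed, with the feed divided out. I therefore expected 98.5% in Friday's.

5. **The other flasks.** In Monday's, the coupling half-life of 56.1 s is shorter than the time. Intermediate is then flat and target grows linearly, so the divisor becomes 2. I neglected the side reaction there, and 1.76 h⁻¹ gave about 91.2%. In Wednesday's, the relaxation half-life of target and isomer is 23.7 s, shorter than the time, so I took the equilibrium share of 11.1%. For Thursday's the equilibrium share is 9.11%, and I did not reckon the side product in either warm flask. My lead was Friday's.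

6. **The forecast.** It also named Friday's, with 97.8% there, 10.3% for Wednesday's, 7.4% for Thursday's and 90.5% for Monday's. Its ground for the cold flasks was that “target is formed slowly and has had little time”. Its Friday's figure lies below mine, and its Wednesday's figure lies below my equilibrium share.

7. **The simulation.** Friday's led, with 98.4% there, 10.5% in Wednesday's, 7.74% in Thursday's and 89.4% in Monday's. Every forecast answer held.

In Friday's, the half-life of target by the side reaction at 1.84 min was 140 min, shorter than the 57 h by forward isomerisation yet long against the 6.0 min, and the drain number 1.51% stands beside a lost share of 1.60%. With 8.0 mM of substrate in the same flask, the side reaction's pace scaled with the charge gives 94.1%, and that neighbour flask read 94.0%.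

Its constants belong to no real substance.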